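**Retrosynthetic overview**
- Both quinones are unmasked last by oxidative demethylation of a meso bis(2,5-dimethoxyaryl)succinate. No ring is built: both six-membered rings come intact from 4-methoxyphenol.
- The meso diester comes from the 2,3-diarylbutenedioate by conjugate reduction and base equilibration; the butenedioate is the dehydrated aldol adduct.
- Key C2–C3 bond: intermolecular aldol addition of the lithium enolate of methyl (3-geranyl-2,5-dimethoxyphenyl)acetate to methyl (3-geranyl-2,5-dimethoxyphenyl)glyoxylate.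
- Both halves come from one aryl bromide, 1-bromo-3-geranyl-2,5-dimethoxybenzene (malonate arylation/Krapcho for the acetate; Br–Li exchange/dimethyl oxalate for the glyoxylate).
- That bromide comes from 4-methoxyphenol by dibromination, O-methylation and one Br–Li exchange/copper-mediated geranylation.

Assumption: the descriptors in the SMILES (2S,3R on a C2–C3 unit with identical substituents) define the meso diastereomer, which is achiral; only the relative (meso) configuration has to be controlled.

Abbreviation: geranyl = (2E)-3,7-dimethylocta-2,6-dien-1-yl throughout.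

**Step 1**
Reactants: 1 4-methoxyphenol
Product: 3 2,6-dibromo-4-methoxyphenol, via 2-bromo-4-methoxyphenol 2 (not isolated)
Conditions: Br2 (2.1 equiv), CH2Cl2, 0 °C to rt
Reagents that add atoms: bromine, BrBr
Why: Electrophilic aromatic bromination goes twice ortho to the free OH, the strongest donor, because its para position is blocked by OMe.

**Step 2**
Reactants: 3 2,6-dibromo-4-methoxyphenol
Product: 4 1,3-dibromo-2,5-dimethoxybenzene
Conditions: MeI (1.5 equiv), K2CO3, acetone, reflux
Reagents that add atoms: iodomethane, CI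
Why: Williamson O-methylation of an acidic, fully ionised 2,6-dibromophenoxide is clean despite the flanking bromines.

**Step 3**
Reactants: 4 1,3-dibromo-2,5-dimethoxybenzene; 5 geranyl bromide
Product: 8 1-bromo-3-geranyl-2,5-dimethoxybenzene, via bromoaryllithium 6 (not isolated), via bromoarylcopper 7 (not isolated)
Conditions: n-BuLi (1.0 equiv), THF, −78 °C; CuBr·SMe2 (1.0 equiv), −78 to −40 °C; 5 (1.2 equiv), −78 °C to rt
Reagents that add atoms: none
Why: Bromine–lithium exchange stops at the mono-anion at −78 °C, and the derived arylcopper undergoes SN2-selective allylic substitution with retention of the E alkene, since attack at the disubstituted terminus would create a quaternary carbon.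

**Step 4**
Reactants: 8 1-bromo-3-geranyl-2,5-dimethoxybenzene; 9 dimethyl oxalate
Product: 11 methyl (3-geranyl-2,5-dimethoxyphenyl)(oxo)acetate, via geranylaryllithium 10 (not isolated)
Conditions: n-BuLi (1.05 equiv), THF, −78 °C; cannulated into 9 (3 equiv), THF, −78 °C; AcOH quench
Reagents that add atoms: none
Why: Br–Li exchange followed by Claisen-type acyl substitution on excess oxalate under inverse addition gives the α-keto ester, the chelated tetrahedral adduct preventing a second addition.

**Step 5**
Reactants: 8 1-bromo-3-geranyl-2,5-dimethoxybenzene; 12 dimethyl malonate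
Product: 13 dimethyl 2-(3-geranyl-2,5-dimethoxyphenyl)propanedioate
Conditions: 12 (1.5 equiv), Pd(dba)2 (2 mol %), P(t-Bu)3·HBF4 (4 mol %), K3PO4 (3 equiv), toluene, 80 °C
Reagents that add atoms: none
Why: Palladium-catalysed malonate α-arylation (Buchwald–Hartwig-type enolate coupling) works on hindered, electron-rich aryl bromides with the bulky trialkylphosphine, and the meta-placed trisubstituted alkenes cannot undergo Heck cyclisation.

**Step 6**
Reactants: 13 dimethyl 2-(3-geranyl-2,5-dimethoxyphenyl)propanedioate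
Product: 14 methyl (3-geranyl-2,5-dimethoxyphenyl)acetate
Conditions: LiCl (2 equiv), H2O (2 equiv), DMSO, 140 °C
Reagents that add atoms: none
Why: Krapcho dealkoxycarbonylation of an aryl malonate is fast under neutral conditions that leave the geranyl alkenes and aryl ethers untouched.

**Step 7**
Reactants: 14 methyl (3-geranyl-2,5-dimethoxyphenyl)acetate; 11 methyl (3-geranyl-2,5-dimethoxyphenyl)(oxo)acetate
Product: 16 dimethyl 2-hydroxy-2,3-bis(3-geranyl-2,5-dimethoxyphenyl)butanedioate (mixture of both racemic diastereomers), via lithium enolate 15 (not isolated)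
Conditions: LiN(SiMe3)2 (1.1 equiv), THF, −78 °C; 11 (0.95 equiv), −78 °C, 1 h; AcOH, −78 °C
Reagents that add atoms: none
Why: Directed crossed aldol addition: the keto ester has no α-hydrogen and its ketone is the most electrophilic carbonyl, a cold acidic quench suppresses retro-aldol, and the two uncontrolled stereocentres are erased in step 8.

**Step 8**
Reactants: 16 dimethyl 2-hydroxy-2,3-bis(3-geranyl-2,5-dimethoxyphenyl)butanedioate
Product: 18 dimethyl 2,3-bis(3-geranyl-2,5-dimethoxyphenyl)but-2-enedioate (E/Z mixture), via sulfamate ester 17 (not isolated)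
Conditions: methyl N-(triethylammoniosulfonyl)carbamate (Burgess reagent, 2.5 equiv), toluene, rt to 70 °C
Reagents that add atoms: none
Why: Burgess dehydration of a tertiary β-hydroxy ester proceeds by syn-elimination of the only β-hydrogen, which is acidified by the second ester, under neutral conditions that spare the geranyl chains.

**Step 9**
Reactants: 18 dimethyl 2,3-bis(3-geranyl-2,5-dimethoxyphenyl)but-2-enedioate
Product: 19 dimethyl 2,3-bis(3-geranyl-2,5-dimethoxyphenyl)butanedioate (meso and racemic diastereomers)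
Conditions: Mg turnings (10 equiv), MeOH, 0 °C to rt; aq. NH4Cl
Reagents that add atoms: none
Why: Dissolving-metal conjugate reduction by single-electron transfer attacks only the aryl-conjugated diester alkene, both isomers of 18 converge, and the two stereocentres arise from enolate protonation without control.

**Step 10**
Reactants: 19 dimethyl 2,3-bis(3-geranyl-2,5-dimethoxyphenyl)butanedioate (diastereomer mixture)
Product: 20 dimethyl (2R,3S)-2,3-bis(3-geranyl-2,5-dimethoxyphenyl)butanedioate (meso)
Conditions: NaOMe (0.3 equiv), MeOH/THF, 50 °C; AcOH; SiO2 chromatography; racemic fraction resubmitted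
Reagents that add atoms: none
Why: Base-mediated epimerisation through the ester enolates sets the relative configuration under thermodynamic control, the meso isomer being expected to be favoured because only it can place both aryl groups and both esters anti; the racemic diastereomer is separated and recycled.

**Step 11**
Reactants: 20 dimethyl (2R,3S)-2,3-bis(3-geranyl-2,5-dimethoxyphenyl)butanedioate
Product: 22 dimethyl (2R,3S)-2,3-bis(5-geranyl-3,6-dioxocyclohexa-1,4-dien-1-yl)butanedioate (target), via monoquinone 21 (not isolated)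
Conditions: (NH4)2Ce(NO3)6 (5 equiv), MeCN/H2O 2:1, 0 °C, 15 min
Reagents that add atoms: water, O
Why: Oxidative demethylation by tetravalent cerium (electron transfer from each dimethoxyarene, then ipso attack of water) gives the quinones without touching the isolated alkenes or any bond at the stereocentres, so the meso configuration is carried over.

**Compound list**
1 | 4-methoxyphenol | COc1ccc(O)cc1 | starting material
2 | 2-bromo-4-methoxyphenol | COc1ccc(O)c(Br)c1 | intermediate (not isolated)
3 | 2,6-dibromo-4-methoxyphenol | COc1cc(Br)c(O)c(Br)c1 | intermediate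
4 | 1,3-dibromo-2,5-dimethoxybenzene | COc1cc(Br)c(OC)c(Br)c1 | intermediate
5 | geranyl bromide, (2E)-1-bromo-3,7-dimethylocta-2,6-diene | BrC/C=C(\C)CCC=C(C)C | starting material
6 | (3-bromo-2,5-dimethoxyphenyl)lithium | [Li]c1cc(OC)cc(Br)c1OC | intermediate (not isolated)
7 | (3-bromo-2,5-dimethoxyphenyl)copper | [Cu]c1cc(OC)cc(Br)c1OC | intermediate (not isolated)
8 | 1-bromo-3-geranyl-2,5-dimethoxybenzene | COc1cc(Br)c(OC)c(C/C=C(\C)CCC=C(C)C)c1 | intermediate
9 | dimethyl oxalate | COC(=O)C(=O)OC | starting material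
10 | (3-geranyl-2,5-dimethoxyphenyl)lithium | [Li]c1cc(OC)cc(C/C=C(\C)CCC=C(C)C)c1OC | intermediate (not isolated)
11 | methyl (3-geranyl-2,5-dimethoxyphenyl)(oxo)acetate | COC(=O)C(=O)c1cc(OC)cc(C/C=C(\C)CCC=C(C)C)c1OC | intermediate
12 | dimethyl malonate | COC(=O)CC(=O)OC | starting material
13 | dimethyl 2-(3-geranyl-2,5-dimethoxyphenyl)propanedioate | COC(=O)C(C(=O)OC)c1cc(OC)cc(C/C=C(\C)CCC=C(C)C)c1OC | intermediate
14 | methyl (3-geranyl-2,5-dimethoxyphenyl)acetate | COC(=O)Cc1cc(OC)cc(C/C=C(\C)CCC=C(C)C)c1OC | intermediate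
15 | lithium enolate of 14 (enolate geometry not defined) | COC(O[Li])=Cc1cc(OC)cc(C/C=C(\C)CCC=C(C)C)c1OC | intermediate (not isolated)
16 | dimethyl 2-hydroxy-2,3-bis(3-geranyl-2,5-dimethoxyphenyl)butanedioate, both racemic diastereomers (C2 and C3 undefined) | COC(=O)C(c1cc(OC)cc(C/C=C(\C)CCC=C(C)C)c1OC)C(O)(C(=O)OC)c1cc(OC)cc(C/C=C(\C)CCC=C(C)C)c1OC | intermediate
17 | triethylammonium salt of the N-(methoxycarbonyl)sulfamate ester of 16 | COC(=O)C(c1cc(OC)cc(C/C=C(\C)CCC=C(C)C)c1OC)C(OS(=O)(=O)[N-]C(=O)OC)(C(=O)OC)c1cc(OC)cc(C/C=C(\C)CCC=C(C)C)c1OC.CC[NH+](CC)CC | intermediate (not isolated)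
18 | dimethyl 2,3-bis(3-geranyl-2,5-dimethoxyphenyl)but-2-enedioate, E/Z mixture at the central alkene | COC(=O)C(c1cc(OC)cc(C/C=C(\C)CCC=C(C)C)c1OC)=C(C(=O)OC)c1cc(OC)cc(C/C=C(\C)CCC=C(C)C)c1OC | intermediate
19 | dimethyl 2,3-bis(3-geranyl-2,5-dimethoxyphenyl)butanedioate, meso plus racemic diastereomer | COC(=O)C(c1cc(OC)cc(C/C=C(\C)CCC=C(C)C)c1OC)C(C(=O)OC)c1cc(OC)cc(C/C=C(\C)CCC=C(C)C)c1OC | intermediate
20 | dimethyl (2R,3S)-2,3-bis(3-geranyl-2,5-dimethoxyphenyl)butanedioate (meso) | COC(=O)[C@H](c1cc(OC)cc(C/C=C(\C)CCC=C(C)C)c1OC)[C@@H](C(=O)OC)c1cc(OC)cc(C/C=C(\C)CCC=C(C)C)c1OC | intermediate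
21 | monoquinone: dimethyl 2-(5-geranyl-3,6-dioxocyclohexa-1,4-dien-1-yl)-3-(3-geranyl-2,5-dimethoxyphenyl)butanedioate, racemic, relative configuration as in 20 (one enantiomer drawn) | COC(=O)[C@H](C1=CC(=O)C=C(C/C=C(\C)CCC=C(C)C)C1=O)[C@@H](C(=O)OC)c1cc(OC)cc(C/C=C(\C)CCC=C(C)C)c1OC | intermediate (not isolated)
22 | dimethyl (2R,3S)-2,3-bis(5-geranyl-3,6-dioxocyclohexa-1,4-dien-1-yl)butanedioate (meso) | COC(=O)[C@H](C1=CC(=O)C=C(C/C=C(\C)CCC=C(C)C)C1=O)[C@@H](C(=O)OC)C1=CC(=O)C=C(C/C=C(\C)CCC=C(C)C)C1=O | target

**Totals**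
Total step count: 11. Longest linear sequence: 10 steps (1, 2, 3, 5, 6, 7, 8, 9, 10, 11) from 4-methoxyphenol; step 4 is a one-step branch from 8.

**Three steps most likely to fail**

Step 7 (aldol to a hindered aryl keto ester; retro-aldol or low conversion). The fallback sets out from 14 and 11 and comes back at 18. LiOH in THF/H2O saponifies 14 to (3-geranyl-2,5-dimethoxyphenyl)acetic acid F1 and, at 0 °C, 11 to (3-geranyl-2,5-dimethoxyphenyl)(oxo)acetic acid F2. Heating F1 and F2 in Ac2O with Et3N at 90 °C gives 3,4-bis(3-geranyl-2,5-dimethoxyphenyl)furan-2,5-dione F3 by a Perkin-type aldol condensation, in which irreversible dehydration and ring closure drain the reversible addition. K2CO3 in MeOH opens the anhydride to the potassium salt of the (Z)-half ester F4, which is methylated in the same flask with MeI in DMF to the Z isomer of 18. The route resumes at step 9.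

Step 10 (the meso:racemic equilibrium may be only modestly favourable, and the two oily diesters may be hard to separate). The fallback sets out from 19 and comes back at 20. LiOH in THF/MeOH/H2O at 50 °C followed by acidification gives 2,3-bis(3-geranyl-2,5-dimethoxyphenyl)butanedioic acid as a diastereomer mixture F5. The less soluble (2R,3S)-2,3-bis(3-geranyl-2,5-dimethoxyphenyl)butanedioic acid F6 (meso) is isolated by fractional crystallisation from EtOAc/heptane, relying on the much lower solubility of meso-2,3-diarylsuccinic acids. It is re-esterified without epimerisation using Me3SiCHN2 in MeOH/toluene at 0 °C to give 20. The racemic acid in the mother liquor is esterified the same way and returned to step 10.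

Step 11 (fourfold oxidation in acidic nitrate medium; risk of quinone coupling, nitration or decomposition of the product, whose C–H bonds next to the quinones are labile). The fallback sets out from 20 and comes back at 22. Anodic oxidation (Pt anode, undivided cell, constant current, LiClO4, 2,6-lutidine, MeOH, 0 °C) converts both rings into quinone bis(dimethyl ketal)s, giving dimethyl (2R,3S)-2,3-bis(5-geranyl-3,3,6,6-tetramethoxycyclohexa-1,4-dien-1-yl)butanedioate F7, which can be purified. Mild hydrolysis (5 % aq. AcOH in acetone, rt) then releases the bis-quinone 22 without any oxidant or strong acid present.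

**Further compounds**
F1 | step 7 | (3-geranyl-2,5-dimethoxyphenyl)acetic acid | OC(=O)Cc1cc(OC)cc(C/C=C(\C)CCC=C(C)C)c1OC
F2 | step 7 | (3-geranyl-2,5-dimethoxyphenyl)(oxo)acetic acid | OC(=O)C(=O)c1cc(OC)cc(C/C=C(\C)CCC=C(C)C)c1OC
F3 | step 7 | 3,4-bis(3-geranyl-2,5-dimethoxyphenyl)furan-2,5-dione | O=C1OC(=O)C(c2cc(OC)cc(C/C=C(\C)CCC=C(C)C)c2OC)=C1c1cc(OC)cc(C/C=C(\C)CCC=C(C)C)c1OC
F4 | step 7 | potassium (2Z)-4-methoxy-4-oxo-2,3-bis(3-geranyl-2,5-dimethoxyphenyl)but-2-enoate | COC(=O)/C(c1cc(OC)cc(C/C=C(\C)CCC=C(C)C)c1OC)=C(c1cc(OC)cc(C/C=C(\C)CCC=C(C)C)c1OC)\C(=O)[O-].[K+]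
F5 | step 10 | 2,3-bis(3-geranyl-2,5-dimethoxyphenyl)butanedioic acid, meso plus racemic diastereomer | OC(=O)C(c1cc(OC)cc(C/C=C(\C)CCC=C(C)C)c1OC)C(C(=O)O)c1cc(OC)cc(C/C=C(\C)CCC=C(C)C)c1OC
F6 | step 10 | (2R,3S)-2,3-bis(3-geranyl-2,5-dimethoxyphenyl)butanedioic acid (meso) | OC(=O)[C@H](c1cc(OC)cc(C/C=C(\C)CCC=C(C)C)c1OC)[C@@H](C(=O)O)c1cc(OC)cc(C/C=C(\C)CCC=C(C)C)c1OC
F7 | step 11 | dimethyl (2R,3S)-2,3-bis(5-geranyl-3,3,6,6-tetramethoxycyclohexa-1,4-dien-1-yl)butanedioate (meso) | COC(=O)[C@H](C1=CC(OC)(OC)C=C(C/C=C(\C)CCC=C(C)C)C1(OC)OC)[C@@H](C(=O)OC)C1=CC(OC)(OC)C=C(C/C=C(\C)CCC=C(C)C)C1(OC)OC
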